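Q is the aim, and the choice for the next flask is whether 2.00 equiv of G will do or the 4 equiv of the grey run must stay.

- grey: J 34 mM; G 4 equiv; run made earlier
- flask: J 34 mM; G 2.00 equiv; time 6.0 min

- grey (time / s: J / %, Q / %): 20.0: 56.9, 41.2; 40.0: 35.0, 60.5; 50.0: 28.1, 67.0; 80.0: 15.0, 78.4; 90.0: 12.1, 80.5; 120: 7.0, 85.1

(each reading ± 0.3 percentage points)

* part of the J that has reacted at 6.0 min
* share of the unused G that is free and not bound as Z, at 6.0 min

- the numbers in the tables scatter with a standard deviation of 0.3 percentage points
- a reading or a percentage of Q counts all its forms, free or not
- the earlier runs do not show how much of G is bound; that part of a forecast is a guess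

The reckoning here takes the binding of G as Z to be fast and tight, which is an assumption: each J passing through the step with G spends one G there and ties up a second as Z. The cover, the equivalents of G charged over the 2 G that each passing J costs, is 1.00 in this flask. It is the stoichiometric ratio of the charge to that double demand. The free part of the charged G is then one minus passage over cover, passage being the fraction of charged J that has gone through that step. The grey run has twice this flask's cover, at 2.00. At its last reading, Q is 91.5 % of the J used.

The forecast gives c 92 % and fr 55 %, with “about 0.5 is bound, so roughly 55% is free”. Its c, with the grey run's Q share assumed to carry over, gives this flask a passage of 84.2 %. The cover then puts fr at 27.3 %, lower than the forecast's. The recipe at 2.00 equiv is run once as a trial and judged on its Q, not on c: G is raised if Q falls short of the 85.1 % at the grey run's last reading.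

The flask gives c 92.2 % and fr 33.7 %, so the forecast's fr stands 21 percentage points too high.

    J + G → E + Q (k = 0.230 L mol⁻¹ s⁻¹)
    J + Q → X (k = 0.0820 L mol⁻¹ s⁻¹)
    D ⇌ Q, rate k3*(cs3 - [Q]) while solid is left; crystals form when [Q] > cs3 (solubility = 19.0 mM, k = 1.10 s⁻¹)
    G + E ⇌ Z, settled at all times (K = 14000 L mol⁻¹)

At 6.00 min the flask holds Q 67.8 % and X 24.4 %. Each X counts two J, one of them passed, so passage is 80.0 %. The cover then leaves 20.0 % of the G free against 20.2 % simulated, and fr comes to 33.4 %. The neighbour with 5.00 equiv of G has cover 2.50 and passage 96.4 %, which leaves 61.4 % free against 61 % simulated, and it ends with Q at 92.7 %. The flask is not at rest: by 60.0 min c reaches >99.9 %, passage 85.0 % leaves 15.0 % of the G free against 15.3 % simulated, Q gains 2.2 points, and X ends at 30.0 %.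

All runs are simulated with made-up constants; scatter was added.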